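Ring A (C1–C6) is a resorcinol monomethyl ether: C3–OH and C5–OMe are 1,3 to each other, C1 carries the C7–C8 arm, and C2, C4 and C6 carry 4-hydroxybenzyl groups. This is the oxygen pattern of a folded C1/C5/C3 tricarbonyl chain in which C1 was a ketone and C2 the α-carbon of the C3 ketone.
Retrosynthesis: the three O-benzyl groups and the C7=C8 alkene are restored first. Ring A is then cut at C1–C2 (aldol condensation and aromatisation), giving an open-chain cinnamoyl diketone whose C5 carbonyl is a methyl enol ether. That chain is cut at C3–C2 (alkyllithium on a lactone carbonyl) and at C1–C6 (vinylogous aldol with (E)-3-methoxycinnamaldehyde). The remaining β-methoxy enoate comes from methyl acetoacetate by γ-benzylation (C6–CH2Ar), α-benzylation (C4–CH2Ar) and O-methylation (C5–OMe).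
Forward: the chain is joined in the order C6–CH2Ar, C4–CH2Ar, C5–OMe, C6–C1 (held for a while as a δ-lactone between O–C1 and C3), C3–C2, then oxidation at C1. Ring A is the only lasting ring and closes in step 8; one hydrogenation finishes the route.
Stereochemistry: the target has no stereocentre. The sp3 centres of the intermediates (C4, C6, C1, C2) form racemic or as mixtures and all end as sp2 carbons of ring A. The E alkene comes from the enal and is saturated at the end. The enol ether geometry needed for closure (C3 cis to C6) is locked by the lactone of step 4.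
The C1 unit is attached to C6 at the ester stage, where C6 is the only acidic carbon, because a β-methoxy enone with a free α′ methylene (C2) would be enolised and acylated at C2 instead.

Key step: step 8

Remark: locants C1–C8 are those of the target (ring A = C1–C6, arm = C7 and C8) and denote the same atoms in every intermediate; aldehyde 7 and alcohol 10 are taken as purchased materials.

Step 1
Reactants: 1 methyl acetoacetate; 2 4-(benzyloxy)benzyl chloride
Product: 3 methyl 5-[4-(benzyloxy)phenyl]-3-oxopentanoate
Conditions: NaH, THF, 0 °C; n-BuLi, 0 °C; then 2, 0 °C → rt; aq. HCl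
Reagents that add atoms: none
Why: The acetoacetate dianion reacts with the benzylic chloride only at its more basic terminal carbon (γ-alkylation of a β-keto ester dianion), which should form the C6–CH2Ar bond without touching the central methylene.

Step 2
Reactants: 3 methyl 5-[4-(benzyloxy)phenyl]-3-oxopentanoate; 2 4-(benzyloxy)benzyl chloride
Product: 4 methyl 2-[4-(benzyloxy)benzyl]-5-[4-(benzyloxy)phenyl]-3-oxopentanoate
Conditions: NaH, THF–DMF, 0 °C; 2 (1 equiv), NaI (cat.), rt → 50 °C
Reagents that add atoms: none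
Why: The sodium enolate of the β-keto ester is C-alkylated at the doubly activated C4 by the reactive benzylic halide (acetoacetic ester alkylation), one equivalent of base and halide holding it at the mono-benzyl stage; the new centre is racemic and becomes sp2 in step 3.

Step 3
Reactants: 4 methyl 2-[4-(benzyloxy)benzyl]-5-[4-(benzyloxy)phenyl]-3-oxopentanoate
Product: 6 methyl (2E)-2-[4-(benzyloxy)benzyl]-5-[4-(benzyloxy)phenyl]-3-methoxypent-2-enoate, via dimethyl ketal 5 (not isolated)
Conditions: HC(OMe)3 (neat), H2SO4 (cat.), rt → 60 °C, volatiles distilled off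
Reagents that add atoms: trimethyl orthoformate, COC(OC)OC
Why: Acid-catalysed ketalisation of the ketone and loss of methanol (enol ether formation from a β-keto ester) should give the conjugated β-methoxy enoate as the more stable E isomer, and since only the ketone oxygen can be etherified the later C5–OMe of ring A is placed without any regiochemical choice.

Step 4
Reactants: 6 methyl (2E)-2-[4-(benzyloxy)benzyl]-5-[4-(benzyloxy)phenyl]-3-methoxypent-2-enoate; 7 (2E)-3-(3-methoxyphenyl)prop-2-enal
Product: 9 3,5-bis[4-(benzyloxy)benzyl]-4-methoxy-6-[(E)-2-(3-methoxyphenyl)ethenyl]-5,6-dihydro-2H-pyran-2-one, via lithium aldolate 8 (not isolated)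
Conditions: LiN(iPr)2, THF, −78 °C; 7, −78 → 0 °C; AcOH
Reagents that add atoms: none
Why: The ester has no α′ hydrogen, so the amide base can only deprotonate C6, and the dienolate should add 1,2 to the enal through its γ terminus (vinylogous aldol addition), after which the alkoxide closes onto the cis ester (lactonisation), draining the reversible aldol equilibria into the 4-methoxy-5,6-dihydropyran-2-one and locking C3 cis to C6; the two new sp3 centres (C1, C6) form without control as a racemic cis/trans mixture and are erased later.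

Step 5
Reactants: 10 2-[4-(benzyloxy)phenyl]ethanol
Product: 11 1-(benzyloxy)-4-(2-iodoethyl)benzene
Conditions: I2, PPh3, imidazole, CH2Cl2, 0 °C → rt
Reagents that add atoms: iodine, II
Why: In this Appel-type iodination the primary alcohol is activated as an alkoxyphosphonium ion and displaced by iodide in an SN2 reaction, giving the iodide needed for clean lithium–iodine exchange.

Step 6
Reactants: 11 1-(benzyloxy)-4-(2-iodoethyl)benzene; 9 3,5-bis[4-(benzyloxy)benzyl]-4-methoxy-6-[(E)-2-(3-methoxyphenyl)ethenyl]-5,6-dihydro-2H-pyran-2-one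
Product: 14 (1E,5E)-4,6-bis[4-(benzyloxy)benzyl]-9-[4-(benzyloxy)phenyl]-3-hydroxy-5-methoxy-1-(3-methoxyphenyl)nona-1,5-dien-7-one, via alkyllithium 12 (not isolated), via lithium lactolate 13 (not isolated)
Conditions: 11, t-BuLi (2 equiv), Et2O–pentane, −78 °C; then 9, THF, −78 °C; AcOH, −78 °C → rt
Reagents that add atoms: none
Why: Lithium–iodine exchange gives the primary alkyllithium, which should add once to the lactone carbonyl at −78 °C (addition of an organolithium to a lactone halted at the tetrahedral lactolate), and protonation releases the δ-hydroxy β-methoxy enone with the new C3–C2 bond and with the enol ether geometry inherited from the ring; no lasting stereocentre is created.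

Step 7
Reactants: 14 (1E,5E)-4,6-bis[4-(benzyloxy)benzyl]-9-[4-(benzyloxy)phenyl]-3-hydroxy-5-methoxy-1-(3-methoxyphenyl)nona-1,5-dien-7-one
Product: 15 (1E,5E)-4,6-bis[4-(benzyloxy)benzyl]-9-[4-(benzyloxy)phenyl]-5-methoxy-1-(3-methoxyphenyl)nona-1,5-diene-3,7-dione
Conditions: Dess–Martin periodinane, pyridine, CH2Cl2, 0 °C → rt
Reagents that add atoms: none
Why: Dess–Martin oxidation of the secondary allylic alcohol at C1 should give the cinnamoyl ketone under buffered, near-neutral conditions that spare the vinylogous ester, the benzyl ethers and the alkene, and because the cyclic hemiketal form has no oxidisable C–H the open chain is drawn off completely.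

Step 8
Reactants: 15 (1E,5E)-4,6-bis[4-(benzyloxy)benzyl]-9-[4-(benzyloxy)phenyl]-5-methoxy-1-(3-methoxyphenyl)nona-1,5-diene-3,7-dione
Product: 18 2,4,6-tris[4-(benzyloxy)benzyl]-3-methoxy-5-[(E)-2-(3-methoxyphenyl)ethenyl]phenol, via aldol adduct 16 (not isolated), via cyclohexadienone 17 (not isolated)
Conditions: KOtBu, t-BuOH–THF, rt → 60 °C; AcOH
Reagents that add atoms: none
Why: tert-Butoxide in tert-butanol keeps all enolates in exchange, so although the doubly activated C6–H is removed first and reversibly, the small share of the C2 enolate of the C3 ketone should add to the C1 ketone and form the C1–C2 bond. The closure is an intramolecular aldol addition of the 6-(enolendo)-exo-trig type; the β-hydroxy ketone 16 then loses water by an E1cB path to the cross-conjugated dienone 17, and removal of the C6 proton gives the phenoxide, aromatisation making the sequence irreversible. The closest known reaction type is the base-induced aldol cyclisation of 3,5,7-triketones and their mono enol ethers to resorcinol derivatives, as in stilbene biosynthesis. The sp3 centres of 15, 16 and 17 all become sp2 carbons of ring A, so no stereocentre has to be controlled and only the E geometry of the C7=C8 alkene is carried through. Regioselectivity rests on three features of 15: C7 is an alkene carbon and cannot enolise towards C1, the C3 carbonyl is a deactivated vinylogous ester and a poor acceptor, and the C5 oxygen is already fixed as its methyl ether while the E enol ether holds C3 and C6 cis. A bulky, non-nucleophilic alkoxide is chosen to suppress retro-Claisen cleavage of the C1–C6 bond and conjugate addition to the cinnamoyl group.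

Step 9
Reactants: 18 2,4,6-tris[4-(benzyloxy)benzyl]-3-methoxy-5-[(E)-2-(3-methoxyphenyl)ethenyl]phenol
Product: 19 2,4,6-tris(4-hydroxybenzyl)-3-methoxy-5-[2-(3-methoxyphenyl)ethyl]phenol
Conditions: H2 (1 atm), Pd/C, EtOAc–MeOH, rt
Reagents that add atoms: none
Why: Heterogeneous hydrogenation over palladium on carbon should saturate the disubstituted C7=C8 alkene and cleave the three aryl benzyl ethers by hydrogenolysis in one operation, while the aryl methyl ethers, the diarylmethane C–C bonds and the arene rings are inert under these conditions.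

Compound list
1 | methyl acetoacetate (methyl 3-oxobutanoate) | CC(=O)CC(=O)OC | starting material
2 | 4-(benzyloxy)benzyl chloride | ClCc1ccc(OCc2ccccc2)cc1 | starting material
3 | methyl 5-[4-(benzyloxy)phenyl]-3-oxopentanoate | COC(=O)CC(=O)CCc1ccc(OCc2ccccc2)cc1 | intermediate
4 | methyl 2-[4-(benzyloxy)benzyl]-5-[4-(benzyloxy)phenyl]-3-oxopentanoate (racemic) | COC(=O)C(Cc1ccc(OCc2ccccc2)cc1)C(=O)CCc1ccc(OCc2ccccc2)cc1 | intermediate
5 | methyl 2-[4-(benzyloxy)benzyl]-5-[4-(benzyloxy)phenyl]-3,3-dimethoxypentanoate (racemic; not isolated) | COC(=O)C(Cc1ccc(OCc2ccccc2)cc1)C(OC)(OC)CCc1ccc(OCc2ccccc2)cc1 | intermediate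
6 | methyl (2E)-2-[4-(benzyloxy)benzyl]-5-[4-(benzyloxy)phenyl]-3-methoxypent-2-enoate | COC(=O)/C(Cc1ccc(OCc2ccccc2)cc1)=C(/OC)CCc1ccc(OCc2ccccc2)cc1 | intermediate
7 | (2E)-3-(3-methoxyphenyl)prop-2-enal ((E)-3-methoxycinnamaldehyde) | COc1cccc(/C=C/C=O)c1 | starting material
8 | lithium alkoxide of methyl (2E,6E)-2,4-bis[4-(benzyloxy)benzyl]-5-hydroxy-3-methoxy-7-(3-methoxyphenyl)hepta-2,6-dienoate (racemic mixture of diastereomers; not isolated) | COC(=O)/C(Cc1ccc(OCc2ccccc2)cc1)=C(/OC)C(Cc1ccc(OCc2ccccc2)cc1)C([O-])/C=C/c1cccc(OC)c1.[Li+] | intermediate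
9 | 3,5-bis[4-(benzyloxy)benzyl]-4-methoxy-6-[(E)-2-(3-methoxyphenyl)ethenyl]-5,6-dihydro-2H-pyran-2-one (racemic; 5,6-cis/trans mixture) | O=C1OC(/C=C/c2cccc(OC)c2)C(Cc2ccc(OCc3ccccc3)cc2)C(OC)=C1Cc1ccc(OCc2ccccc2)cc1 | intermediate
10 | 2-[4-(benzyloxy)phenyl]ethanol | OCCc1ccc(OCc2ccccc2)cc1 | starting material
11 | 1-(benzyloxy)-4-(2-iodoethyl)benzene | ICCc1ccc(OCc2ccccc2)cc1 | intermediate
12 | {2-[4-(benzyloxy)phenyl]ethyl}lithium (not isolated) | [Li]CCc1ccc(OCc2ccccc2)cc1 | intermediate
13 | lithium salt of 3,5-bis[4-(benzyloxy)benzyl]-2-{2-[4-(benzyloxy)phenyl]ethyl}-4-methoxy-6-[(E)-2-(3-methoxyphenyl)ethenyl]-5,6-dihydro-2H-pyran-2-ol (mixture of diastereomers; not isolated) | [Li+].[O-]C1(CCc2ccc(OCc3ccccc3)cc2)OC(/C=C/c2cccc(OC)c2)C(Cc2ccc(OCc3ccccc3)cc2)C(OC)=C1Cc1ccc(OCc2ccccc2)cc1 | intermediate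
14 | (1E,5E)-4,6-bis[4-(benzyloxy)benzyl]-9-[4-(benzyloxy)phenyl]-3-hydroxy-5-methoxy-1-(3-methoxyphenyl)nona-1,5-dien-7-one (racemic mixture of diastereomers at C3 and C4 of this name; C3 of the target cis to C6 on the enol ether) | COc1cccc(/C=C/C(O)C(Cc2ccc(OCc3ccccc3)cc2)/C(OC)=C(/Cc2ccc(OCc3ccccc3)cc2)C(=O)CCc2ccc(OCc3ccccc3)cc2)c1 | intermediate
15 | (1E,5E)-4,6-bis[4-(benzyloxy)benzyl]-9-[4-(benzyloxy)phenyl]-5-methoxy-1-(3-methoxyphenyl)nona-1,5-diene-3,7-dione (racemic at C6 of the target numbering; C3 and C6 cis on the enol ether) | COc1cccc(/C=C/C(=O)C(Cc2ccc(OCc3ccccc3)cc2)/C(OC)=C(/Cc2ccc(OCc3ccccc3)cc2)C(=O)CCc2ccc(OCc3ccccc3)cc2)c1 | intermediate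
16 | 2,4,6-tris[4-(benzyloxy)benzyl]-5-hydroxy-3-methoxy-5-[(E)-2-(3-methoxyphenyl)ethenyl]cyclohex-2-en-1-one (mixture of diastereomers; not isolated) | COc1cccc(/C=C/C2(O)C(Cc3ccc(OCc4ccccc4)cc3)C(=O)C(Cc3ccc(OCc4ccccc4)cc3)=C(OC)C2Cc2ccc(OCc3ccccc3)cc2)c1 | intermediate
17 | 2,4,6-tris[4-(benzyloxy)benzyl]-3-methoxy-5-[(E)-2-(3-methoxyphenyl)ethenyl]cyclohexa-2,5-dien-1-one (racemic; not isolated) | COc1cccc(/C=C/C2=C(Cc3ccc(OCc4ccccc4)cc3)C(=O)C(Cc3ccc(OCc4ccccc4)cc3)=C(OC)C2Cc2ccc(OCc3ccccc3)cc2)c1 | intermediate
18 | 2,4,6-tris[4-(benzyloxy)benzyl]-3-methoxy-5-[(E)-2-(3-methoxyphenyl)ethenyl]phenol | COc1cccc(/C=C/c2c(Cc3ccc(OCc4ccccc4)cc3)c(O)c(Cc3ccc(OCc4ccccc4)cc3)c(OC)c2Cc2ccc(OCc3ccccc3)cc2)c1 | intermediate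
19 | 2,4,6-tris(4-hydroxybenzyl)-3-methoxy-5-[2-(3-methoxyphenyl)ethyl]phenol (achiral) | COc1cccc(CCc2c(Cc3ccc(O)cc3)c(O)c(Cc3ccc(O)cc3)c(OC)c2Cc2ccc(O)cc2)c1 | target

Total step count: 9. Longest linear sequence: 8 steps (steps 1, 2, 3, 4, 6, 7, 8 and 9, from methyl acetoacetate); step 5 is a one-step side branch.

Steps most likely to fail

Step 6. The alkyllithium may act as a base at C6–H of the lactone, after which β-elimination of the carboxylate opens the ring to a dienoic acid. Alternatively the lactolate may collapse early and take up a second equivalent of the reagent. The fallback sets out from lactone 9. Reduction with iBu2AlH in CH2Cl2 at −78 °C should stop at the lactol F1, which has no acidifying carbonyl group. An excess of alkyllithium 12 would deprotonate it, open it to the hydroxy enal alkoxide and add to the aldehyde, giving the allylic diol F2. Oxidation of both secondary alcohols with Dess–Martin periodinane and pyridine would then come back to the route at diketone 15, so that steps 6 and 7 are replaced.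

Step 8. The substrate may rest as its C6 enolate, in which both the C1 and the C3 carbonyl groups are tied up, so that closure at the crowded C1 ketone stalls, or the C1–C6 bond may be cleaved by a retro-Claisen path. The fallback sets out from 15. Hydrolysis of the enol ether with dilute aqueous HCl in THF at 0 °C should give the free triketone F3, in which C2 is the α-carbon of a true ketone. Mild base (K2CO3 in aqueous methanol, rt) would fold it by the same C2-to-C1 aldol condensation to the symmetric resorcinol F4. Because its two hydroxyl groups are equivalent, mono-O-methylation with one equivalent of MeI and K2CO3 in acetone can give only one monomethyl ether, stilbene 18, where the route is rejoined; unchanged F4 is recycled and over-methylated material is separated.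

Step 4. The dienolate of the tetrasubstituted enoate may form slowly or react through its α-carbon (C4), and the lithium methoxide released on lactonisation may open the product by elimination. The fallback sets out from β-keto ester 4. Its dianion (NaH, then n-BuLi, THF, 0 °C) would add through C6 to aldehyde 7 to give the δ-hydroxy β-keto ester F5. Ring closure (aqueous KOH, then acid) gives the 4-hydroxy-5,6-dihydropyran-2-one F6, and O-methylation with Me2SO4 and K2CO3 in acetone comes back to the route at lactone 9. Steps 3 and 4 are replaced, and the enol ether is made on the ring, where only the cis geometry exists.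

Further compounds
F1 | step 6 | 3,5-bis[4-(benzyloxy)benzyl]-4-methoxy-6-[(E)-2-(3-methoxyphenyl)ethenyl]-5,6-dihydro-2H-pyran-2-ol (mixture of diastereomers) | OC1OC(/C=C/c2cccc(OC)c2)C(Cc2ccc(OCc3ccccc3)cc2)C(OC)=C1Cc1ccc(OCc2ccccc2)cc1
F2 | step 6 | (1E,5E)-4,6-bis[4-(benzyloxy)benzyl]-9-[4-(benzyloxy)phenyl]-5-methoxy-1-(3-methoxyphenyl)nona-1,5-diene-3,7-diol (mixture of diastereomers) | COc1cccc(/C=C/C(O)C(Cc2ccc(OCc3ccccc3)cc2)/C(OC)=C(/Cc2ccc(OCc3ccccc3)cc2)C(O)CCc2ccc(OCc3ccccc3)cc2)c1
F3 | step 8 | (1E)-4,6-bis[4-(benzyloxy)benzyl]-9-[4-(benzyloxy)phenyl]-1-(3-methoxyphenyl)non-1-ene-3,5,7-trione (mixture of diastereomers and enol forms) | COc1cccc(/C=C/C(=O)C(Cc2ccc(OCc3ccccc3)cc2)C(=O)C(Cc2ccc(OCc3ccccc3)cc2)C(=O)CCc2ccc(OCc3ccccc3)cc2)c1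
F4 | step 8 | 2,4,6-tris[4-(benzyloxy)benzyl]-5-[(E)-2-(3-methoxyphenyl)ethenyl]benzene-1,3-diol | COc1cccc(/C=C/c2c(Cc3ccc(OCc4ccccc4)cc3)c(O)c(Cc3ccc(OCc4ccccc4)cc3)c(O)c2Cc2ccc(OCc3ccccc3)cc2)c1
F5 | step 4 | methyl (6E)-2,4-bis[4-(benzyloxy)benzyl]-5-hydroxy-7-(3-methoxyphenyl)-3-oxohept-6-enoate (mixture of diastereomers) | COC(=O)C(Cc1ccc(OCc2ccccc2)cc1)C(=O)C(Cc1ccc(OCc2ccccc2)cc1)C(O)/C=C/c1cccc(OC)c1
F6 | step 4 | 3,5-bis[4-(benzyloxy)benzyl]-4-hydroxy-6-[(E)-2-(3-methoxyphenyl)ethenyl]-5,6-dihydro-2H-pyran-2-one (racemic; 5,6-cis/trans mixture) | O=C1OC(/C=C/c2cccc(OC)c2)C(Cc2ccc(OCc3ccccc3)cc2)C(O)=C1Cc1ccc(OCc2ccccc2)cc1
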